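**Retrosynthetic overview**

1. The two resorcinol rings are bought; the only ring made is the 22-membered [7.7]paracyclophane, closed in the last step. Two identical chloro-resorcinol monomers are joined head-to-tail by a double Friedel–Crafts C-alkylation (CylK-type, SN2 with inversion at each secondary C–Cl): first the intermolecular aryl–C bond, then the ring-closing one. Both aryl-bearing stereocentres are set here and the product is the target itself.
2. Monomer ⇒ cross-metathesis then hydrogenation (C3–C4 bond) of a resorcinol crotyl carbamate and (S)-5,9,9-trichloronon-1-ene.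
3. Crotyl carbamate ⇒ Brown (Z)-crotylboration of 3,5-bis(silyloxy)benzaldehyde (sets C1 and C2, syn), then carbamoylation with desilylation.
4. Trichloride ⇒ (S)-1,2-epoxy-5-hexene (hydrolytic kinetic resolution) plus an acetal Grignard; Appel inversion gives the C–Cl centre; the aldehyde becomes CHCl2.

Assumption: recombinant CylK (His6-tagged, from a commercially synthesised gene expressed in E. coli) is treated as a catalyst prepared in-house, not as a starting material; every atom of the target comes from commercial chemicals.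

**Route**

Step 1
Reactants: 1 3,5-dihydroxybenzaldehyde
Product: 2 3,5-bis(tert-butyldimethylsilyloxy)benzaldehyde
Conditions: TBSCl (2.2 equiv), imidazole, DMF, 0 °C to rt
Reagents that add atoms: tert-butyldimethylsilyl chloride, CC(C)(C)[Si](C)(C)Cl
Why: Standard silyl ether formation masks both phenols, which would otherwise protonate the crotylborane of the next step; no stereocentre is involved.

Step 2
Reactants: 2 3,5-bis(tert-butyldimethylsilyloxy)benzaldehyde
Product: 4 (1R,2S)-1-[3,5-bis(tert-butyldimethylsilyloxy)phenyl]-2-methylbut-3-en-1-ol, via O-borinate ester 3 (not isolated)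
Conditions: cis-2-butene, KOtBu, n-BuLi, THF, −78 to −45 °C; (+)-B-methoxydiisopinocampheylborane (from (−)-α-pinene), −78 °C; BF3·OEt2; then 2, −78 °C; NaBO3·4H2O, THF/H2O, rt
Reagents that add atoms: cis-2-butene, C/C=C\C (delivered as the (Z)-crotyldiisopinocampheylborane made in the flask)
Why: Brown asymmetric crotylboration runs through a closed chair transition state, so the Z-crotyl geometry gives the 1,2-syn pair and the (−)-α-pinene-derived isopinocampheyl groups direct attack to the re face of the aryl aldehyde, setting C1 (R) and C2 (S) together.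

Step 3
Reactants: 4 (1R,2S)-1-[3,5-bis(tert-butyldimethylsilyloxy)phenyl]-2-methylbut-3-en-1-ol
Product: 6 (1R,2S)-1-(3,5-dihydroxyphenyl)-2-methylbut-3-en-1-yl carbamate, via N-trichloroacetyl carbamate 5 (not isolated)
Conditions: Cl3CC(O)NCO, CH2Cl2, 0 °C; then K2CO3 (20 mol %), MeOH, rt, under argon
Reagents that add atoms: trichloroacetyl isocyanate, O=C=NC(=O)C(Cl)(Cl)Cl
Why: Kocovsky carbamoylation of the only free hydroxyl, followed by base-catalysed methanolysis that removes the trichloroacetyl group and both phenolic silyl ethers in the same flask, leaves the alkyl carbamate and both stereocentres untouched.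

Step 4
Reactants: 7 rac-2-(but-3-en-1-yl)oxirane (1,2-epoxy-5-hexene)
Product: 8 (S)-2-(but-3-en-1-yl)oxirane
Conditions: (S,S)-(salen)Co(OAc) [acetate of trivalent cobalt with (S,S)-N,N'-bis(3,5-di-tert-butylsalicylidene)cyclohexane-1,2-diamine] (0.5 mol %), H2O (0.55 equiv), 0 °C to rt; distil
Reagents that add atoms: none
Why: In the Jacobsen hydrolytic kinetic resolution the (S,S)-catalyst hydrolyses the (R)-epoxide selectively, leaving the (S)-epoxide in >99% ee (50% maximum yield), which is the source of the later C–Cl stereocentre.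

Step 5
Reactants: 8 (S)-2-(but-3-en-1-yl)oxirane; 9 2-(2-bromoethyl)-1,3-dioxolane
Product: 11 (R)-1-(1,3-dioxolan-2-yl)oct-7-en-4-ol, via Grignard reagent 10 (not isolated)
Conditions: 9, Mg, THF, 30 °C; then CuI (10 mol %), 8, −30 to 0 °C; H2O
Reagents that add atoms: none
Why: Copper-catalysed Grignard opening of a terminal epoxide occurs at the CH2 terminus (SN2), so the stereocentre is untouched and becomes the (R)-alcohol, while the dioxolane carries the future CHCl2 carbon.

Step 6
Reactants: 11 (R)-1-(1,3-dioxolan-2-yl)oct-7-en-4-ol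
Product: 12 (S)-2-(4-chlorooct-7-en-1-yl)-1,3-dioxolane
Conditions: PPh3 (1.5 equiv), CCl4, CH2Cl2, 40 °C
Reagents that add atoms: carbon tetrachloride, ClC(Cl)(Cl)Cl
Why: In the Appel reaction chloride displaces the alkoxyphosphonium by SN2 with inversion, turning the (R)-alcohol into the (S)-chloride under neutral conditions that spare the acetal and the alkene.

Step 7
Reactants: 12 (S)-2-(4-chlorooct-7-en-1-yl)-1,3-dioxolane
Product: 13 (S)-5-chloronon-8-enal
Conditions: 1 M HCl, THF, rt
Reagents that add atoms: water, O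
Why: Acid-catalysed acetal hydrolysis frees the aldehyde; the unactivated secondary chloride and the terminal alkene are inert to dilute aqueous acid at room temperature.

Step 8
Reactants: 13 (S)-5-chloronon-8-enal
Product: 14 (S)-5,9,9-trichloronon-1-ene
Conditions: Ph3PO (15 mol %), (COCl)2 (1.3 equiv), CHCl3, rt
Reagents that add atoms: oxalyl chloride, ClC(=O)C(=O)Cl
Why: Catalytic Appel-type deoxydichlorination: Ph3PO and oxalyl chloride give Ph3PCl2, which converts the aldehyde C=O into CHCl2 and regenerates Ph3PO, without touching the remote C–Cl stereocentre or the alkene.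

Step 9
Reactants: 6 (1R,2S)-1-(3,5-dihydroxyphenyl)-2-methylbut-3-en-1-yl carbamate; 14 (S)-5,9,9-trichloronon-1-ene
Product: 15 (1R,2S,3E,7S)-7,11,11-trichloro-1-(3,5-dihydroxyphenyl)-2-methylundec-3-en-1-yl carbamate
Conditions: second-generation Hoveyda–Grubbs catalyst (5 mol %), 14 (2.5 equiv), CH2Cl2, 40 °C
Reagents that add atoms: none
Why: Olefin cross-metathesis between a hindered α-branched (type 2) olefin and an excess of an unhindered terminal (type 1) olefin favours the cross product; the ruthenium carbene tolerates free phenols, the primary carbamate and alkyl chlorides, and no stereocentre is affected (E/Z does not matter, the alkene is reduced next).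

Step 10
Reactants: 15 (1R,2S,3E,7S)-7,11,11-trichloro-1-(3,5-dihydroxyphenyl)-2-methylundec-3-en-1-yl carbamate
Product: 16 (1R,2S,7R)-7,11,11-trichloro-1-(3,5-dihydroxyphenyl)-2-methylundecyl carbamate
Conditions: H2 (1 atm), RhCl(PPh3)3 (5 mol %), benzene/EtOH 1:1, rt
Reagents that add atoms: none
Why: Homogeneous hydrogenation with Wilkinson's catalyst saturates the disubstituted alkene without hydrogenolysis of the benzylic C–O bond or any C–Cl bond and without double-bond migration into the C2 stereocentre (the C7 descriptor changes from S to R only because the CIP ranking changes).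

Step 11
Reactants: 16 (1R,2S,7R)-7,11,11-trichloro-1-(3,5-dihydroxyphenyl)-2-methylundecyl carbamate (two molecules)
Product: 18 CNP0205627.1 (target [7.7]paracyclophane bis-carbamate), via linear head-to-tail dimer 17 (not isolated)
Conditions: CylK (recombinant, 10 mol %), HEPES buffer (50 mM, pH 7.8), MgCl2 (10 mM), CaCl2 (5 mM), 5% DMSO, 0.5 mM 16, 37 °C, 24 h
Reagents that add atoms: none
Why: Proposed new method: CylK's known reaction is a stereoinvertive SN2-type Friedel–Crafts C-alkylation of the resorcinol 2-position by an unactivated secondary alkyl chloride (Asp-assisted phenol deprotonation, hydrogen bonding of Arg/Tyr to the departing chloride), and it is here asked to accept a monomer carrying the C1 carbamate and a dichloromethyl terminus, which is untested, but both changes lie away from the reacting aryl C–H and C7–Cl centres and the enzyme already tolerates varied resorcinols and secondary halides; each (7R)-chloride is inverted to the (S)-aryl centre of the target, the first alkylation being intermolecular and head-to-tail and the second closing the 22-membered ring, and the closest known reaction is the CylK-catalysed dimerisation of the native chloro-alkylresorcinol to cylindrocyclophane F.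

**Compound list**

1 | 3,5-dihydroxybenzaldehyde | O=Cc1cc(O)cc(O)c1 | starting material
2 | 3,5-bis(tert-butyldimethylsilyloxy)benzaldehyde | O=Cc1cc(O[Si](C)(C)C(C)(C)C)cc(O[Si](C)(C)C(C)(C)C)c1 | intermediate
3 | (1R,2S)-1-[3,5-bis(tert-butyldimethylsilyloxy)phenyl]-2-methylbut-3-en-1-yl diisopinocampheylborinate | C=C[C@H](C)[C@@H](OB([C@H]1C[C@H]2C[C@@H]([C@@H]1C)C2(C)C)[C@H]1C[C@H]2C[C@@H]([C@@H]1C)C2(C)C)c1cc(O[Si](C)(C)C(C)(C)C)cc(O[Si](C)(C)C(C)(C)C)c1 | intermediate (not isolated)
4 | (1R,2S)-1-[3,5-bis(tert-butyldimethylsilyloxy)phenyl]-2-methylbut-3-en-1-ol | C=C[C@H](C)[C@@H](O)c1cc(O[Si](C)(C)C(C)(C)C)cc(O[Si](C)(C)C(C)(C)C)c1 | intermediate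
5 | (1R,2S)-1-[3,5-bis(tert-butyldimethylsilyloxy)phenyl]-2-methylbut-3-en-1-yl N-(trichloroacetyl)carbamate | C=C[C@H](C)[C@@H](OC(=O)NC(=O)C(Cl)(Cl)Cl)c1cc(O[Si](C)(C)C(C)(C)C)cc(O[Si](C)(C)C(C)(C)C)c1 | intermediate (not isolated)
6 | (1R,2S)-1-(3,5-dihydroxyphenyl)-2-methylbut-3-en-1-yl carbamate | C=C[C@H](C)[C@@H](OC(N)=O)c1cc(O)cc(O)c1 | intermediate
7 | rac-2-(but-3-en-1-yl)oxirane | C=CCCC1CO1 | starting material
8 | (S)-2-(but-3-en-1-yl)oxirane | C=CCC[C@H]1CO1 | intermediate
9 | 2-(2-bromoethyl)-1,3-dioxolane | BrCCC1OCCO1 | starting material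
10 | [2-(1,3-dioxolan-2-yl)ethyl]magnesium bromide | Br[Mg]CCC1OCCO1 | intermediate (not isolated)
11 | (R)-1-(1,3-dioxolan-2-yl)oct-7-en-4-ol | C=CCC[C@H](O)CCCC1OCCO1 | intermediate
12 | (S)-2-(4-chlorooct-7-en-1-yl)-1,3-dioxolane | C=CCC[C@@H](Cl)CCCC1OCCO1 | intermediate
13 | (S)-5-chloronon-8-enal | C=CCC[C@@H](Cl)CCCC=O | intermediate
14 | (S)-5,9,9-trichloronon-1-ene | C=CCC[C@@H](Cl)CCCC(Cl)Cl | intermediate
15 | (1R,2S,3E,7S)-7,11,11-trichloro-1-(3,5-dihydroxyphenyl)-2-methylundec-3-en-1-yl carbamate | NC(=O)O[C@@H](c1cc(O)cc(O)c1)[C@@H](C)/C=C/CC[C@@H](Cl)CCCC(Cl)Cl | intermediate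
16 | (1R,2S,7R)-7,11,11-trichloro-1-(3,5-dihydroxyphenyl)-2-methylundecyl carbamate | NC(=O)O[C@@H](c1cc(O)cc(O)c1)[C@@H](C)CCCC[C@@H](Cl)CCCC(Cl)Cl | intermediate
17 | linear head-to-tail dimer: 16 C-alkylated at the resorcinol 2-position by C7 of a second molecule of 16 (new centre S); one secondary chloride and one unsubstituted resorcinol remain | NC(=O)O[C@@H](c1cc(O)cc(O)c1)[C@@H](C)CCCC[C@@H](CCCC(Cl)Cl)c1c(O)cc(cc1O)[C@H](OC(N)=O)[C@@H](C)CCCC[C@@H](Cl)CCCC(Cl)Cl | intermediate (not isolated)
18 | CNP0205627.1: C2-symmetric [7.7]paracyclophane, each bridge aryl–CH(OCONH2)(R)–CH(CH3)(S)–(CH2)4–CH[(CH2)3CHCl2](S)–aryl | C[C@H]1CCCC[C@@H](CCCC(Cl)Cl)c2c(O)cc(cc2O)[C@H](OC(N)=O)[C@@H](C)CCCC[C@@H](CCCC(Cl)Cl)c2c(O)cc(cc2O)[C@@H]1OC(N)=O | target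

**Totals and risks**

Total step count: 11. Longest linear sequence: 8 (steps 4 to 11, from 7 to 18).

Most likely to fail, first: step 11. The enzyme may reject a monomer that carries the carbamate next to the nucleophilic ring. The fallback restores the biosynthetic order, ring first and carbamate last, and sets out from 4. K2CO3/MeOH gives (1R,2S)-1-(3,5-dihydroxyphenyl)-2-methylbut-3-en-1-ol F1. Cross-metathesis with 14 (second-generation Hoveyda–Grubbs catalyst, CH2Cl2, 40 °C) gives 5-[(1R,2S,3E,7S)-7,11,11-trichloro-1-hydroxy-2-methylundec-3-en-1-yl]benzene-1,3-diol F2. Hydrogenation (H2, RhCl(PPh3)3) gives 5-[(1R,2S,7R)-7,11,11-trichloro-1-hydroxy-2-methylundecyl]benzene-1,3-diol F3, which differs from the native CylK substrate only by the C1 hydroxyl and the terminal chlorines. CylK converts it, through the linear head-to-tail dimer of the hydroxy series F4, into the macrocyclic bis(benzylic alcohol), the descarbamoyl analogue of 18, F5. Excess trichloroacetyl isocyanate then acylates all six hydroxyls to the hexakis(N-trichloroacetylcarbamate) of the macrocycle F6. K2CO3/MeOH removes the six trichloroacetyl groups and cleaves the four aryl carbamates (E1cB loss from the phenoxide leaving group), while the two alkyl carbamates stay. The route is rejoined at 18.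

Second: step 8. The enolisable aldehyde may give vinyl chloride or α-chlorination products with the chlorophosphonium reagent. The fallback sets out from 13 and uses the Takeda hydrazone route, which is a copper-mediated oxidative process instead of oxygen activation at phosphorus. Hydrazine hydrate in MeOH over molecular sieves gives (S)-5-chloronon-8-enal hydrazone F7. CuCl2 (6 equiv) and Et3N in MeOH at rt oxidise it to (S)-5-chloro-9-diazonon-1-ene F8, which loses N2 on copper chloride and takes up two chlorides. The route is rejoined at 14.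

Third: step 9. The free resorcinol and primary carbamate of 6 may slow the ruthenium catalyst or make the hindered olefin too unreactive. The fallback changes the protecting-group logic and the order of events and sets out from 4. Carbamoylation with trichloroacetyl isocyanate proceeds through 5 as before, but the trichloroacetyl group is cleaved on neutral Al2O3, which keeps both silyl ethers and gives (1R,2S)-1-[3,5-bis(tert-butyldimethylsilyloxy)phenyl]-2-methylbut-3-en-1-yl carbamate F9. Cross-metathesis of this non-phenolic, lipophilic partner with 14 gives (1R,2S,3E,7S)-1-[3,5-bis(tert-butyldimethylsilyloxy)phenyl]-7,11,11-trichloro-2-methylundec-3-en-1-yl carbamate F10. K2CO3/MeOH then frees the phenols and the route is rejoined at 15.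

**Further compounds**

F1 | step 11 | (1R,2S)-1-(3,5-dihydroxyphenyl)-2-methylbut-3-en-1-ol | C=C[C@H](C)[C@@H](O)c1cc(O)cc(O)c1
F2 | step 11 | 5-[(1R,2S,3E,7S)-7,11,11-trichloro-1-hydroxy-2-methylundec-3-en-1-yl]benzene-1,3-diol | O[C@@H](c1cc(O)cc(O)c1)[C@@H](C)/C=C/CC[C@@H](Cl)CCCC(Cl)Cl
F3 | step 11 | 5-[(1R,2S,7R)-7,11,11-trichloro-1-hydroxy-2-methylundecyl]benzene-1,3-diol | O[C@@H](c1cc(O)cc(O)c1)[C@@H](C)CCCC[C@@H](Cl)CCCC(Cl)Cl
F4 | step 11 | linear head-to-tail dimer of the hydroxy series | O[C@@H](c1cc(O)cc(O)c1)[C@@H](C)CCCC[C@@H](CCCC(Cl)Cl)c1c(O)cc(cc1O)[C@H](O)[C@@H](C)CCCC[C@@H](Cl)CCCC(Cl)Cl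
F5 | step 11 | macrocyclic bis(benzylic alcohol), the descarbamoyl analogue of 18 | C[C@H]1CCCC[C@@H](CCCC(Cl)Cl)c2c(O)cc(cc2O)[C@H](O)[C@@H](C)CCCC[C@@H](CCCC(Cl)Cl)c2c(O)cc(cc2O)[C@@H]1O
F6 | step 11 | hexakis(N-trichloroacetylcarbamate) of the macrocycle | C[C@H]1CCCC[C@@H](CCCC(Cl)Cl)c2c(OC(=O)NC(=O)C(Cl)(Cl)Cl)cc(cc2OC(=O)NC(=O)C(Cl)(Cl)Cl)[C@H](OC(=O)NC(=O)C(Cl)(Cl)Cl)[C@@H](C)CCCC[C@@H](CCCC(Cl)Cl)c2c(OC(=O)NC(=O)C(Cl)(Cl)Cl)cc(cc2OC(=O)NC(=O)C(Cl)(Cl)Cl)[C@@H]1OC(=O)NC(=O)C(Cl)(Cl)Cl
F7 | step 8 | (S)-5-chloronon-8-enal hydrazone | C=CCC[C@@H](Cl)CCCC=NN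
F8 | step 8 | (S)-5-chloro-9-diazonon-1-ene | C=CCC[C@@H](Cl)CCCC=[N+]=[N-]
F9 | step 9 | (1R,2S)-1-[3,5-bis(tert-butyldimethylsilyloxy)phenyl]-2-methylbut-3-en-1-yl carbamate | C=C[C@H](C)[C@@H](OC(N)=O)c1cc(O[Si](C)(C)C(C)(C)C)cc(O[Si](C)(C)C(C)(C)C)c1
F10 | step 9 | (1R,2S,3E,7S)-1-[3,5-bis(tert-butyldimethylsilyloxy)phenyl]-7,11,11-trichloro-2-methylundec-3-en-1-yl carbamate | NC(=O)O[C@@H](c1cc(O[Si](C)(C)C(C)(C)C)cc(O[Si](C)(C)C(C)(C)C)c1)[C@@H](C)/C=C/CC[C@@H](Cl)CCCC(Cl)Cl
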